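The catechol is disconnected at both phenolic C–O bonds, on ring carbons C2 and C3 next to the ester-bearing C1, back to two C–B bonds that arise together from a 2,3-aryne. The key step exploits exactly this feature, two like heteroatoms on adjacent carbons of the benzene ring: platinum-catalysed addition of B2pin2 across the aryne triple bond makes the C2–B and C3–B bonds in one operation, and perborate then turns them into the hydroxyls. The aryne precursor is the C22 alkyl benzoate carrying triflate at C2 and trimethylsilyl at C3; all organolithium chemistry is done on 2,6-dibromophenol before the ester exists.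

Key step: step 6

Remark on the chemistry: the side chain is read as 20-methylhenicosyl (nineteen CH2 groups between the ester oxygen and the isopropyl end); the target has no stereocentre, so no step needs stereocontrol.

Step 1
Reactants: 1 16-bromohexadecan-1-ol; 2 1-bromo-4-methylpentane
Product: 5 20-methylhenicosan-1-ol, via 4-methylpentylmagnesium bromide 3 (not isolated), via bromomagnesium 16-bromohexadecan-1-olate 4 (not isolated)
Conditions: 2, Mg, THF, 40 °C; then 1 (one third of an equivalent relative to the Grignard reagent), Li2CuCl4 (3 mol %), THF, −78 °C → rt; aq. NH4Cl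
Reagents that add atoms: none
Why: Li2CuCl4-catalysed alkyl–alkyl Grignard cross-coupling, established for unprotected ω-bromo alcohols: the first equivalent of 3 only deprotonates the hydroxyl to the inert alkoxide 4, whose primary bromide is then displaced through a transient alkylcopper species; no stereocentre is formed.

Step 2
Reactants: 6 2,6-dibromophenol
Product: 9 2-bromo-6-(trimethylsilyl)phenol, via (2,6-dibromophenoxy)trimethylsilane 7 (not isolated), via (2-bromo-6-lithiophenoxy)trimethylsilane 8 (not isolated)
Conditions: HMDS (neat), 80 °C, then evaporation; n-BuLi (1.05 equiv), THF, −78 °C → rt; aq. NH4Cl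
Reagents that add atoms: hexamethyldisilazane (HMDS), C[Si](C)(C)N[Si](C)(C)C
Why: O-silylation, bromine–lithium exchange and anionic 1,3 O→C silyl migration (retro-Brook rearrangement) form the standard entry to ortho-silylphenols; one equivalent of n-BuLi exchanges a single bromine and the phenoxide formed is inert.

Step 3
Reactants: 9 2-bromo-6-(trimethylsilyl)phenol
Product: 11 2-hydroxy-3-(trimethylsilyl)benzoic acid, via lithium 2-lithio-6-(trimethylsilyl)phenolate 10 (not isolated)
Conditions: n-BuLi (2.2 equiv), THF, −78 → 0 °C; CO2 (g), −78 °C → rt; cold 1 M HCl to pH 3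
Reagents that add atoms: carbon dioxide, O=C=O
Why: Deprotonation and bromine–lithium exchange on the lithium phenoxide give the C,O-dilithio species 10, whose aryllithium carbon is carboxylated by CO2 (organolithium carboxylation); no ester is present yet, so nothing competes, and brief cold dilute acid should leave the aryl–silicon bond intact.

Step 4
Reactants: 11 2-hydroxy-3-(trimethylsilyl)benzoic acid; 5 20-methylhenicosan-1-ol
Product: 12 20-methylhenicosyl 2-hydroxy-3-(trimethylsilyl)benzoate
Conditions: PPh3, DIAD, THF, 0 °C → rt
Reagents that add atoms: none
Why: Mitsunobu esterification: the carboxylic acid is by far the most acidic pronucleophile (the phenol is hydrogen-bonded and flanked by silicon), so the carboxylate displaces the primary alcohol activated as its alkoxyphosphonium salt, under near-neutral conditions that do not endanger the aryl–silicon bond.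

Step 5
Reactants: 12 20-methylhenicosyl 2-hydroxy-3-(trimethylsilyl)benzoate
Product: 13 20-methylhenicosyl 2-(trifluoromethylsulfonyloxy)-3-(trimethylsilyl)benzoate
Conditions: Tf2O, pyridine, CH2Cl2, 0 °C → rt
Reagents that add atoms: trifluoromethanesulfonic anhydride (Tf2O), O=S(=O)(OS(=O)(=O)C(F)(F)F)C(F)(F)F
Why: O-Triflation of a phenol with Tf2O and pyridine (sulfonylation via N-triflylpyridinium) is routine for salicylate esters and for ortho-silylphenols, and the ester and the aryl–silicon bond are inert to it.

Step 6
Reactants: 13 20-methylhenicosyl 2-(trifluoromethylsulfonyloxy)-3-(trimethylsilyl)benzoate; 14 bis(pinacolato)diboron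
Product: 16 20-methylhenicosyl 2,3-bis(4,4,5,5-tetramethyl-1,3,2-dioxaborolan-2-yl)benzoate, via 20-methylhenicosyl 2,3-didehydrobenzoate 15 (not isolated)
Conditions: Pt(dba)2 (5 mol %), 1-adamantyl isocyanide (20 mol %), KF (3 equiv), 18-crown-6 (3 equiv), DME, 80 °C; 13 added slowly to 14 (1.5 equiv)
Reagents that add atoms: none
Why: Fluoride from KF/18-crown-6 attacks silicon at C3 and the resulting aryl anion expels triflate from C2, releasing aryne 15 slowly; in parallel, zerovalent platinum ligated by the isocyanide adds oxidatively into the B–B bond of 14 to give a cis-bis(boryl) complex of divalent platinum, the aryne inserts into one Pt–B bond, and C–B reductive elimination forms the second bond, so that the C2–B and C3–B bonds are both made. The closest known reaction type is the platinum-catalysed diboration of arynes generated from ortho-silylaryl triflates (and of alkynes generally), here applied to an aryne that carries an ester next to the triple bond. No ring is closed and no stereocentre is created. Because both new substituents are the same boryl group, the orientation of addition to the unsymmetrical aryne is irrelevant; the only selectivity needed is chemoselective capture of the aryne by the boryl–platinum species and not by fluoride, by a second aryne or by an ester of another molecule. A low stationary aryne concentration (slow addition of 13, sparingly soluble KF) in the presence of excess 14 should secure this, and the near-neutral anhydrous medium should leave the long-chain ester untouched.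

Step 7
Reactants: 16 20-methylhenicosyl 2,3-bis(4,4,5,5-tetramethyl-1,3,2-dioxaborolan-2-yl)benzoate
Product: 17 Gentiside A (20-methylhenicosyl 2,3-dihydroxybenzoate)
Conditions: NaBO3·4H2O (6 equiv), THF/H2O (1:1), rt, under Ar; then 1 M HCl to pH 3
Reagents that add atoms: sodium perborate (NaBO3·4H2O; dimeric peroxoborate), [Na+].[Na+].O[B-]1(O)OO[B-](O)(O)OO1
Why: Oxidation of arylboronic esters to phenols by perborate (peroxide attack on boron, 1,2-aryl shift from boron to oxygen, hydrolysis) converts both C–B bonds into C–OH; the mildly basic medium at room temperature should spare the long-chain ester, and the catechol stays masked as its borate complex until acidification.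

Compound list
1 | 16-bromohexadecan-1-ol | OCCCCCCCCCCCCCCCCBr | starting material
2 | 1-bromo-4-methylpentane | CC(C)CCCBr | starting material
3 | 4-methylpentylmagnesium bromide | CC(C)CCC[Mg]Br | intermediate
4 | bromomagnesium 16-bromohexadecan-1-olate | Br[Mg]OCCCCCCCCCCCCCCCCBr | intermediate
5 | 20-methylhenicosan-1-ol | CC(C)CCCCCCCCCCCCCCCCCCCO | intermediate
6 | 2,6-dibromophenol | Oc1c(Br)cccc1Br | starting material
7 | (2,6-dibromophenoxy)trimethylsilane | C[Si](C)(C)Oc1c(Br)cccc1Br | intermediate
8 | (2-bromo-6-lithiophenoxy)trimethylsilane | C[Si](C)(C)Oc1c(Br)cccc1[Li] | intermediate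
9 | 2-bromo-6-(trimethylsilyl)phenol | Oc1c(Br)cccc1[Si](C)(C)C | intermediate
10 | lithium 2-lithio-6-(trimethylsilyl)phenolate | [Li]Oc1c([Li])cccc1[Si](C)(C)C | intermediate
11 | 2-hydroxy-3-(trimethylsilyl)benzoic acid | OC(=O)c1cccc([Si](C)(C)C)c1O | intermediate
12 | 20-methylhenicosyl 2-hydroxy-3-(trimethylsilyl)benzoate | CC(C)CCCCCCCCCCCCCCCCCCCOC(=O)c1cccc([Si](C)(C)C)c1O | intermediate
13 | 20-methylhenicosyl 2-(trifluoromethylsulfonyloxy)-3-(trimethylsilyl)benzoate | CC(C)CCCCCCCCCCCCCCCCCCCOC(=O)c1cccc([Si](C)(C)C)c1OS(=O)(=O)C(F)(F)F | intermediate
14 | bis(pinacolato)diboron | CC1(C)OB(OC1(C)C)B1OC(C)(C)C(C)(C)O1 | starting material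
15 | 20-methylhenicosyl 2,3-didehydrobenzoate (the 2,3-aryne) | CC(C)CCCCCCCCCCCCCCCCCCCOC(=O)C1=CC=CC#C1 | intermediate
16 | 20-methylhenicosyl 2,3-bis(4,4,5,5-tetramethyl-1,3,2-dioxaborolan-2-yl)benzoate | CC(C)CCCCCCCCCCCCCCCCCCCOC(=O)c1cccc(B2OC(C)(C)C(C)(C)O2)c1B3OC(C)(C)C(C)(C)O3 | intermediate
17 | Gentiside A (20-methylhenicosyl 2,3-dihydroxybenzoate) | CC(C)CCCCCCCCCCCCCCCCCCCOC(=O)c1cccc(O)c1O | target

Total step count: 7.
Longest linear sequence: 6 steps (steps 2 to 7, from 2,6-dibromophenol 6); step 1 supplies alcohol 5, which joins at step 4.

Steps most likely to fail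

Step 6. The ester-bearing aryne is a new substrate for this known diboration. The aryne may be consumed by fluoride, by oligomerisation or platinum-mediated cyclotrimerisation, or the triflate may be cleaved at sulfur before elimination, so that capture by the bis(boryl)platinum species stays minor. The fallback avoids the aryne altogether and uses known chemistry. It sets out from alcohol 5, which is esterified with commercial 2,3-bis(benzyloxy)benzoic acid (EDC·HCl, DMAP, CH2Cl2, rt) to give 20-methylhenicosyl 2,3-bis(benzyloxy)benzoate F1. Hydrogenolysis of both benzyl ethers (H2, 10% Pd/C, EtOAc/THF, rt) should then deliver the catechol, so the fallback returns to the route at target 17.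

Step 7. Oxidation at the hindered C2–B bond, flanked by the ester and the second boronate, may stall; base-induced protodeboronation at that carbon or air oxidation of the catechol in the basic medium may also erode the product. The fallback changes the boron species before oxidation. It sets out from 16, whose two pinacol esters are exchanged with KHF2 (MeOH/THF/H2O, rt) to give dipotassium [3-(20-methylhenicosyloxycarbonyl)-1,2-phenylene]bis(trifluoroborate) F2. Oxidation of F2 with KHSO5 (used as the triple salt 2KHSO5·KHSO4·K2SO4) in acetone/water at rt, a fast and nearly neutral oxidation of aryltrifluoroborates, should return the route at target 17.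

Step 3. Bromine–lithium exchange on the lithium phenoxide may be incomplete, the dianion may be protonated or butylated before carboxylation, or the aryllithium may add to the lithium carboxylate already formed. The fallback replaces organolithium carboxylation by palladium catalysis. It sets out from 9, which is methoxycarbonylated (Pd(OAc)2, Xantphos, CO 1 atm, Et3N, MeOH/toluene, 80 °C) to give methyl 2-hydroxy-3-(trimethylsilyl)benzoate F3. Saponification of F3 (LiOH, THF/H2O, rt to 40 °C, then mild acidification) returns the route at acid 11.

Further compounds
F1 | step 6 | 20-methylhenicosyl 2,3-bis(benzyloxy)benzoate | CC(C)CCCCCCCCCCCCCCCCCCCOC(=O)c1cccc(OCc2ccccc2)c1OCc3ccccc3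
F2 | step 7 | dipotassium [3-(20-methylhenicosyloxycarbonyl)-1,2-phenylene]bis(trifluoroborate) | CC(C)CCCCCCCCCCCCCCCCCCCOC(=O)c1cccc([B-](F)(F)F)c1[B-](F)(F)F.[K+].[K+]
F3 | step 3 | methyl 2-hydroxy-3-(trimethylsilyl)benzoate | COC(=O)c1cccc([Si](C)(C)C)c1O
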